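## Structural features

The target is a 3,4-dihydroisocoumarin: ring A is a benzene ring with free hydroxyls at C6 and C8, fused through C4a and C8a to the six-membered lactone ring B (C1, O2, C3, C4). C3 carries an unbranched eleven-carbon chain whose C9' is a secondary carbinol, so the chain ends in an ethyl group. The only stereocentres are C3 (R) and C9' (S). Eight methylene groups separate them, so neither can steer the other, an epimer at either one would be very hard to detect or remove, and each centre has to come with high purity from its own source. The two centres share a hidden twofold symmetry, because each carbinol carbon links the long chain to a short arm (C4 or C10') in the same spatial sense. The fragile parts are the lactone, which opens in base, and the electron-rich resorcinol ring, which is sensitive to electrophiles and oxidants; the C8 hydroxyl is hydrogen-bonded to the C1 carbonyl and lowers its reactivity as an acyl group. The real difficulty is ring A: the acyl carbon on C8a, the alkyl carbon on C4a and the oxygens on C8 and C6 must be placed without regiochemical ambiguity and preferably without phenol protection. The key step exploits three facts: C5–C6(O)–C7–C8(O) is a 1,3-dioxygenated diene with C8 at the carboxyl oxidation level, C4–C4a–C8a–C1 maps onto C4 to C1 of an alk-2-ynoate, and the C3 oxygen is placed to close ring B on C1 as soon as ring A exists.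

## Logic of the disconnections

19 to 11 and 15. The first cut removes both rings of 19 at once: the lactone bond O2–C1 and the ring A bonds C5–C4a and C8–C8a. C5 to C8 then fall out as the four-carbon unit 15, whose oxygen substituents already sit where C6 and C8 need them, and C1, C8a, C4a and C4 stay joined as the ynoate end of 11 with the C3 oxygen in place. The gain is that a bicyclic, heavily substituted arene becomes an open chain plus a C4 reagent, with no aromatic substitution, no phenol protection, and both stereocentres outside the reacting atoms. The forward step must add regioselectively to a β-alkylated alkyne that reacts only on heating, the silyl ethers must survive that heating, and one acid treatment must remove every silyl group so that the lactone can close.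

11 to 7 and 8, by way of 10. 11 is the silyl ether of 10, and 10 is cut between the alkyne carbon and its CH2 neighbour (C4a–C4 of the target). A homopropargylic alcohol is the retron of an acetylide opening a terminal oxirane at its CH2, which leaves the carbinol centre untouched. The whole ynoate terminus then comes from the three-carbon compound 8, and the C3 problem becomes the configuration of the oxirane in 7. The metalated form 9 is a weak and thermally labile nucleophile, so the forward step needs Lewis-acid activation at low temperature and attack at the terminal carbon only.

7 to 5, by way of 6. The two C–O bonds of the oxirane are removed to reveal the terminal alkene of 5. The C9' centre is too far away to direct an epoxidation, so the oxirane centre has to be fixed by a catalyst; an unselective epoxidation to 6 followed by a hydrolytic kinetic resolution does this with the highest reliability. The price is that half of 6 is consumed, and the catalyst must tell the two epimers apart regardless of the remote centre.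

5 to 1 and 2, by way of 4 and 3. 5 is the silyl ether of 4, and 4 is cut at C7'–C8', one carbon away from the carbinol. Cutting there lets the chiral-pool oxirane 2 deliver C9' with its configuration intact, while 1 supplies the rest of the chain with the alkene as a latent oxirane. The forward step needs the organometallic 3 to open 2 at the CH2 carbon only.

15 to 12, by way of 13 and 14. The two Si–O bonds of 15 are cut in turn, back to the β-keto ester 12. Each silylation must take place on oxygen, the second one at the vinylogous (γ) position through dienolate 14.

## Other disconnections considered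

Alternative 1: The cut is made in the chain, at C1'–C2' and C7'–C8', and uses the hidden twofold symmetry. Under copper catalysis, 1,6-bis(bromomagnesio)hexane A3 would open two molecules of (R)-epichlorohydrin A2 at the oxirane CH2. The product, (2R,11R)-1,12-dichlorododecane-2,11-diol A1, holds every carbon from C4 to C10' and both carbinol centres.
- In its favour: both stereocentres come from the chiral pool in one step, with no resolution. Base would convert A1 into (2R,2'R)-2,2'-(octane-1,8-diyl)bis(oxirane) A4, which has two electrophilic ends.
- Against it here: the two ends of A4 are identical, yet one must take a methyl nucleophile (C11') and the other the aromatic carbon C4a, so the first opening can only be statistical. The step closes no ring. Ring A would have to arrive as a protected resorcinol nucleophile, and C1 would then have to be installed ortho to the new benzylic carbon, with the regiochemical and protecting-group questions that the chosen plan avoids. A 1,6-bis-Grignard reagent is also harder to prepare cleanly than a mono-Grignard reagent.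
- Comparison: on the stereocentres this alternative is the better plan, since the chosen route discards half of 6 in step 4. Its key step, an epoxide opening, is also mechanistically more reliable than a thermal cycloaddition, and the chain is assembled in fewer steps. On structure it leaves the hardest part, the arene and the lactone, unsolved. Desymmetrisation and arene functionalisation would bring the total to about the nine steps of the chosen route or more, with a statistical step among them.

Alternative 2: The cut takes out the ring oxygen (C1–O2 and O2–C3) and leads back to 2-[(S)-9-hydroxyundecyl]-5,7-bis(methoxymethoxy)indan-1-one A6, racemic at C2. A Baeyer–Villiger monooxygenase, with dioxygen and its nicotinamide cofactor, would insert oxygen between the carbonyl carbon and C2 while the slower enantiomer racemises through its enol. This dynamic kinetic resolution would give (R)-3-[(S)-9-hydroxyundecyl]-6,8-bis(methoxymethoxy)isochroman-1-one A5.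
- In its favour: ring B and the C3 centre would be made in one catalytic step in water at ambient temperature. A dynamic resolution can in principle convert all of the material, which a static resolution such as step 4 cannot.
- Against it here: the alkyl carbon C2 must migrate, but the aryl group of A6, with oxygen ortho and para to the migration origin, is the intrinsically better migrating group; the enzyme would have to override this to avoid the regioisomeric lactone. The substrate combines a substituent next to the carbonyl with a very lipophilic chain, both outside the usual range of such enzymes. The sense of induction at C3 is fixed by the protein. The base needed for racemisation threatens the lactone. C9' must still be set separately.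
- Comparison: in atom economy, mildness of the ring-forming step and stereochemical throughput at C3 the alternative is the better plan. In predictability the chosen plan is better, since each of its steps is a known reaction type on the same substrate class and the configuration at C3 follows from a catalyst of known sense. In step count the two are about equal, because A5 still needs its two acetal groups removed while the chosen route ends at the target.

Alternative 3: The cut is the C4a–C8a bond of ring A, which unfolds the arene into the masked polyketide 6-[(6R,15S)-6,15-bis(tert-butyldimethylsilyloxy)-2,4-dioxoheptadecyl]-2,2-dimethyl-4H-1,3-dioxin-4-one A8. A tertiary amine base would trigger intramolecular aldol addition of the dioxinone α-carbon to the distal ketone, and loss of water and enolisation would give 7-hydroxy-2,2-dimethyl-5-[(2R,11S)-2,11-bis(tert-butyldimethylsilyloxy)tridecyl]-4H-benzo[d][1,3]dioxin-4-one A7.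
- In its favour: ring A forms at room temperature with inherent regiochemistry. The acetonide both protects the C8 oxygen and activates C1, so the later lactonisation by the freed C3 hydroxyl should be easy. In mildness of the arene-forming step it is better than the chosen plan, and in regiochemical certainty it is its equal.
- Against it here: A8 would have to be assembled by acylating a dioxinone keto-enolate with an activated β-silyloxy acyl donor, a partner prone to β-elimination. Such tricarbonyl compounds are tautomeric mixtures and awkward to purify. After A7, two silyl ethers and the acetonide must be removed and ring B closed in further operations.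
- Comparison: both plans build ring A from acyclic carbon with the oxygen pattern already encoded, the alternative by ionic condensation and the chosen one by cycloaddition. The chosen plan is better in step economy: 11 is two steps from 7 and its ring-forming step also closes ring B, whereas the alternative needs more carbon–carbon bond formations before its key step and at least one more operation after it.

Key step: step 9

Remarks on the chemistry:
- The acid stage of step 9 is made strong enough to cleave the tert-butyldimethylsilyl ether as well. The product of the key step is therefore the target itself and no separate deprotection follows. This removes the need for a silyl ether to survive acid that must also lactonise a hydrogen-bonded salicylate.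
- 13 is used as whatever E/Z mixture forms, since both isomers give the same dienolate 14.
- Both oxirane openings occur at the CH2 carbon, so no descriptor changes: (S)-2 leads to 9'S and (R)-7 leads to 3R.

## Route

Step 1
Reactants: 1 9-bromonon-1-ene; 2 (S)-1,2-epoxybutane
Product: 4 (S)-tridec-12-en-3-ol, via non-8-enylmagnesium bromide 3 (not isolated)
Conditions: Mg, THF, rt to 40 °C; then CuI (10 mol%), 2 (1.2 equiv), THF, −30 °C to 0 °C; aq NH4Cl
Reagents that add atoms: none
Why: Copper-catalysed SN2 opening of a monosubstituted oxirane by a primary Grignard reagent goes at the unsubstituted CH2, so the C–O centre of 2 is not touched and appears as the (S)-carbinol; the terminal alkene is inert to the organometallic.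

Step 2
Reactants: 4 (S)-tridec-12-en-3-ol
Product: 5 tert-butyldimethyl{[(3S)-tridec-12-en-3-yl]oxy}silane
Conditions: t-BuMe2SiCl, imidazole, DMF, rt
Reagents that add atoms: tert-butyldimethylsilyl chloride, CC(C)(C)[Si](C)(C)Cl
Why: Standard O-silylation of a secondary alcohol with a silyl chloride and imidazole; the ether is chosen to withstand peracid, the resolution and BF3 at −78 °C, and no stereocentre is involved.

Step 3
Reactants: 5 tert-butyldimethyl{[(3S)-tridec-12-en-3-yl]oxy}silane
Product: 6 2-[(9S)-9-(tert-butyldimethylsilyloxy)undecyl]oxirane (both epimers at the oxirane carbon)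
Conditions: mCPBA, NaHCO3, CH2Cl2, 0 °C to rt
Reagents that add atoms: 3-chloroperoxybenzoic acid, OOC(=O)c1cccc(Cl)c1
Why: Prilezhaev epoxidation of a terminal alkene; the silyloxy centre is eight methylenes away and exerts no facial bias, so both epimers are expected in about equal amounts, and the buffered peracid leaves the silyl ether intact.

Step 4
Reactants: 6 2-[(9S)-9-(tert-butyldimethylsilyloxy)undecyl]oxirane (both epimers)
Product: 7 (2R)-2-[(9S)-9-(tert-butyldimethylsilyloxy)undecyl]oxirane
Conditions: (R,R)-(salen)Co(OAc) (0.5–1 mol%), H2O (0.55 equiv), THF, 0 °C to rt; chromatography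
Reagents that add atoms: none
Why: Hydrolytic kinetic resolution (Jacobsen): the (R,R) complex of trivalent cobalt with the N,N'-bis(3,5-di-tert-butylsalicylidene)cyclohexane-1,2-diamine ligand hydrolyses (S)-configured 2-alkyloxiranes much faster, so the (R)-oxirane epimer should remain and the polar diol is removed on silica. The oxirane centre is thus set by the catalyst alone, the remote centre being too far away to interfere.

Step 5
Reactants: 7 (2R)-2-[(9S)-9-(tert-butyldimethylsilyloxy)undecyl]oxirane; 8 methyl propiolate
Product: 10 methyl (5R,14S)-14-(tert-butyldimethylsilyloxy)-5-hydroxyhexadec-2-ynoate, via methyl 3-lithiopropiolate 9 (not isolated)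
Conditions: 8 (2.5 equiv), n-BuLi, THF, −78 °C; BF3·OEt2, −78 °C; then 7, −78 °C; aq NH4Cl at −78 °C
Reagents that add atoms: none
Why: Yamaguchi–Hirao alkynylation: the BF3-activated oxirane is opened by the lithium acetylide at the less hindered CH2, so the C–O centre is retained and becomes the (5R)-carbinol; the ester-bearing acetylide is generated and used at −78 °C, where it is stable.

Step 6
Reactants: 10 methyl (5R,14S)-14-(tert-butyldimethylsilyloxy)-5-hydroxyhexadec-2-ynoate
Product: 11 methyl (5R,14S)-14-(tert-butyldimethylsilyloxy)-5-(triethylsilyloxy)hexadec-2-ynoate
Conditions: Et3SiCl, imidazole, CH2Cl2, 0 °C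
Reagents that add atoms: chlorotriethylsilane, CC[Si](CC)(CC)Cl
Why: O-silylation under mild base that does not isomerise the ynoate; the triethylsilyl ether keeps the hydroxyl from protonating the ketene acetal diene in step 9 and is the first alkyl silyl ether to fall in the acid stage.

Step 7
Reactants: 12 methyl acetoacetate
Product: 13 methyl 3-(trimethylsilyloxy)but-2-enoate (E/Z mixture)
Conditions: Me3SiCl, Et3N, hexane, rt; filtration, distillation
Reagents that add atoms: chlorotrimethylsilane, C[Si](C)(C)Cl
Why: O-silylation of the enol form of a β-keto ester with a silyl chloride and an amine base (silyl enol ether formation); the geometry of the enol ether is lost in the next step and does not matter.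

Step 8
Reactants: 13 methyl 3-(trimethylsilyloxy)but-2-enoate
Product: 15 1-methoxy-1,3-bis(trimethylsilyloxy)buta-1,3-diene, via lithium dienolate 14 (not isolated)
Conditions: LiN(iPr)2, THF, −78 °C; Me3SiCl, −78 °C to 0 °C; pentane, filtration, used at once
Reagents that add atoms: chlorotrimethylsilane, C[Si](C)(C)Cl
Why: γ-Deprotonation of the vinylogous ester by the lithium amide gives the dienolate, and the hard silicon electrophile traps it on oxygen to give the bis-silyl dienol ether (ketene acetal formation by enolate O-silylation).

Step 9
Reactants: 11 methyl (5R,14S)-14-(tert-butyldimethylsilyloxy)-5-(triethylsilyloxy)hexadec-2-ynoate; 15 1-methoxy-1,3-bis(trimethylsilyloxy)buta-1,3-diene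
Product: 19 (R)-6,8-dihydroxy-3-[(S)-9-hydroxyundecyl]isochroman-1-one, via cyclohexa-1,4-diene cycloadduct 16 (not isolated), via aryl trimethylsilyl ether 17 (not isolated), via tetrahydroxy methyl ester 18 (not isolated)
Conditions: 15 (3 equiv, in portions), PhMe (conc.), sealed tube, 120 °C; then HCl (1.25 M in MeOH), 0 °C to rt; then evaporate, TsOH·H2O (cat.), PhMe, 60 °C
Reagents that add atoms: none
Why: A normal-demand Diels–Alder reaction joins the CH2 terminus of 15 to the ynoate β-carbon (C5–C4a) and the ketene acetal carbon to the α-carbon (C8–C8a) in an asynchronous [4+2] addition, closing ring A intermolecularly as the cyclohexa-1,4-diene 16. Because the dienophile is an alkyne, 16 is already at the arene oxidation level, and loss of methoxytrimethylsilane from the C8 ketal followed by tautomerisation gives the phenol 17 without an oxidant. Methanolic HCl then cleaves the aryl trimethylsilyl, the triethylsilyl and the tert-butyldimethylsilyl ethers, in that order of resistance, to give 18. The C3 hydroxyl attacks the ortho ester carbon C1 in a 6-exo-trig acyl substitution that closes ring B with loss of methanol, and the final warming in toluene with catalytic acid drives this to completion by removing methanol. The closest known reactions are the cycloaddition and aromatisation of 1-alkoxy-1,3-bis(silyloxy)dienes with alk-2-ynoates to 6-substituted 2,4-dihydroxybenzoates and the acid-mediated lactonisation of 2-(2-hydroxyalkyl)benzoates to dihydroisocoumarins. No stereocentre is created: the ketal carbon of 16 disappears on aromatisation, and C3 and C9' are carried over unchanged because lactonisation occurs at the acyl carbon and not at C3. The selectivity needed is regiochemical, and it is secured by matched polarisation, since both oxygen substituents of 15 raise the coefficient at its CH2 terminus and the ester polarises the alkyne toward its β-carbon. The β-alkyl group slows the addition, hence the heat and the excess of diene.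

## Compound list

1 | 9-bromonon-1-ene | C=CCCCCCCCBr | starting material
2 | (S)-1,2-epoxybutane | CC[C@H]1CO1 | starting material
3 | non-8-enylmagnesium bromide | C=CCCCCCCC[Mg]Br | intermediate (not isolated)
4 | (S)-tridec-12-en-3-ol | CC[C@H](O)CCCCCCCCC=C | intermediate
5 | tert-butyldimethyl{[(3S)-tridec-12-en-3-yl]oxy}silane | CC[C@H](O[Si](C)(C)C(C)(C)C)CCCCCCCCC=C | intermediate
6 | 2-[(9S)-9-(tert-butyldimethylsilyloxy)undecyl]oxirane, both epimers at the oxirane carbon | CC[C@H](O[Si](C)(C)C(C)(C)C)CCCCCCCCC1CO1 | intermediate
7 | (2R)-2-[(9S)-9-(tert-butyldimethylsilyloxy)undecyl]oxirane | CC[C@H](O[Si](C)(C)C(C)(C)C)CCCCCCCC[C@@H]1CO1 | intermediate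
8 | methyl propiolate | C#CC(=O)OC | starting material
9 | methyl 3-lithiopropiolate | [Li]C#CC(=O)OC | intermediate (not isolated)
10 | methyl (5R,14S)-14-(tert-butyldimethylsilyloxy)-5-hydroxyhexadec-2-ynoate | COC(=O)C#CC[C@H](O)CCCCCCCC[C@@H](O[Si](C)(C)C(C)(C)C)CC | intermediate
11 | methyl (5R,14S)-14-(tert-butyldimethylsilyloxy)-5-(triethylsilyloxy)hexadec-2-ynoate | COC(=O)C#CC[C@H](O[Si](CC)(CC)CC)CCCCCCCC[C@@H](O[Si](C)(C)C(C)(C)C)CC | intermediate
12 | methyl acetoacetate | CC(=O)CC(=O)OC | starting material
13 | methyl 3-(trimethylsilyloxy)but-2-enoate (E/Z mixture) | COC(=O)C=C(C)O[Si](C)(C)C | intermediate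
14 | lithium 1-methoxy-3-(trimethylsilyloxy)buta-1,3-dien-1-olate | [Li+].COC([O-])=CC(=C)O[Si](C)(C)C | intermediate (not isolated)
15 | 1-methoxy-1,3-bis(trimethylsilyloxy)buta-1,3-diene | COC(O[Si](C)(C)C)=CC(=C)O[Si](C)(C)C | intermediate
16 | methyl 6-methoxy-2-[(2R,11S)-11-(tert-butyldimethylsilyloxy)-2-(triethylsilyloxy)tridecyl]-4,6-bis(trimethylsilyloxy)cyclohexa-1,4-diene-1-carboxylate (either configuration at C6) | COC(=O)C1=C(C[C@H](O[Si](CC)(CC)CC)CCCCCCCC[C@@H](O[Si](C)(C)C(C)(C)C)CC)CC(O[Si](C)(C)C)=CC1(OC)O[Si](C)(C)C | intermediate (not isolated)
17 | methyl 2-hydroxy-6-[(2R,11S)-11-(tert-butyldimethylsilyloxy)-2-(triethylsilyloxy)tridecyl]-4-(trimethylsilyloxy)benzoate | COC(=O)c1c(O)cc(O[Si](C)(C)C)cc1C[C@H](O[Si](CC)(CC)CC)CCCCCCCC[C@@H](O[Si](C)(C)C(C)(C)C)CC | intermediate (not isolated)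
18 | methyl 2,4-dihydroxy-6-[(2R,11S)-2,11-dihydroxytridecyl]benzoate | COC(=O)c1c(O)cc(O)cc1C[C@H](O)CCCCCCCC[C@@H](O)CC | intermediate (not isolated)
19 | (R)-6,8-dihydroxy-3-[(S)-9-hydroxyundecyl]isochroman-1-one | CC[C@H](O)CCCCCCCC[C@@H]1Cc2cc(O)cc(O)c2C(=O)O1 | target

## Step count and least certain steps

Total: 9 steps. Longest linear sequence: 7 steps (steps 1 to 6 and step 9); the diene branch is steps 7 and 8.

Step 9 (key step). The most likely failure is thermal decay of the ketene acetal diene (silyl migration from oxygen to carbon, hydrolysis by traces of water, self-condensation) outrunning its addition to the β-alkylated, singly activated alkyne, which would leave 11 unconsumed. Premature loss of the triethylsilyl ether at 120 °C and sluggish lactonisation are lesser concerns.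

The fallback sets out from 11 and replaces the open-chain diene and its eliminative aromatisation by an Alder–Rickert cycloaddition and cycloreversion with a thermally robust cyclic diene. Commercial 5,5-dimethylcyclohexane-1,3-dione would be O-silylated (Me3SiCl, Et3N) to 5,5-dimethyl-3-(trimethylsilyloxy)cyclohex-2-en-1-one F1 and then, with LiN(iPr)2 and Me3SiCl, converted into 5,5-dimethyl-1,3-bis(trimethylsilyloxy)cyclohexa-1,3-diene F2. Heating 11 with F2 at 140–160 °C should give the bicyclic adduct methyl 8,8-dimethyl-3-[(2R,11S)-11-(tert-butyldimethylsilyloxy)-2-(triethylsilyloxy)tridecyl]-1,5-bis(trimethylsilyloxy)bicyclo[2.2.2]octa-2,5-diene-2-carboxylate F3. Its regiochemistry is the same, because the unsubstituted diene terminus attacks the ynoate β-carbon. Under the same conditions F3 is expected to expel 2-methylpropene by retro-[4+2] cleavage and leave methyl 2,4-bis(trimethylsilyloxy)-6-[(2R,11S)-11-(tert-butyldimethylsilyloxy)-2-(triethylsilyloxy)tridecyl]benzoate F4. Methanolic HCl would convert F4 into 18, where the fallback rejoins the route, and the last operation of step 9 leads on to 19.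

Step 5. The most likely failures are decomposition of the lithiated ester 9 if the temperature rises above −78 °C, and Lewis-acid-induced side reactions of the oxirane (Meinwald rearrangement to the aldehyde, opening by fluoride) or erosion of the silyl ether by BF3.

The fallback sets out from 7 and avoids both the labile acetylide and the Lewis acid. LiC≡CH·H2NCH2CH2NH2 in DMSO should open the oxirane at CH2 to give (4R,13S)-13-(tert-butyldimethylsilyloxy)pentadec-1-yn-4-ol F5. Et3SiCl and imidazole would give (4R,13S)-13-(tert-butyldimethylsilyloxy)-4-(triethylsilyloxy)pentadec-1-yne F6. Deprotonation of the terminal alkyne with n-BuLi at −78 °C and trapping with methyl chloroformate would give 11, where the route is rejoined. This takes three steps in place of steps 5 and 6.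

Step 4. The most likely failure is incomplete kinetic discrimination or over-hydrolysis. It is made worse because residual wrong epimer would be hard to detect, the two stereocentres being far apart. Half of the material is lost by design.

The fallback sets out from 2 and takes the second centre from the chiral pool, with no resolution. Mg should insert selectively into the C–Br bond of 1-bromo-6-chlorohexane to give 6-chlorohexylmagnesium bromide F7. CuI-catalysed opening of 2 by F7 would give (S)-10-chlorodecan-3-ol F8. Silylation (t-BuMe2SiCl, imidazole) would give (S)-tert-butyl[(10-chlorodecan-3-yl)oxy]dimethylsilane F9. Mg in refluxing THF would convert F9 into (S)-8-(tert-butyldimethylsilyloxy)decylmagnesium chloride F10. CuI-catalysed opening of (R)-epichlorohydrin A2 by F10 at −30 °C would give (2R,11S)-11-(tert-butyldimethylsilyloxy)-1-chlorotridecan-2-ol F11. K2CO3 in MeOH would close the oxirane to give 7, where the route is rejoined. This takes four steps in place of steps 1 to 4.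

## Further compounds

F1 | step 9 | 5,5-dimethyl-3-(trimethylsilyloxy)cyclohex-2-en-1-one | CC1(C)CC(=O)C=C(O[Si](C)(C)C)C1
F2 | step 9 | 5,5-dimethyl-1,3-bis(trimethylsilyloxy)cyclohexa-1,3-diene | CC1(C)CC(O[Si](C)(C)C)=CC(O[Si](C)(C)C)=C1
F3 | step 9 | methyl 8,8-dimethyl-3-[(2R,11S)-11-(tert-butyldimethylsilyloxy)-2-(triethylsilyloxy)tridecyl]-1,5-bis(trimethylsilyloxy)bicyclo[2.2.2]octa-2,5-diene-2-carboxylate | COC(=O)C1=C(C[C@H](O[Si](CC)(CC)CC)CCCCCCCC[C@@H](O[Si](C)(C)C(C)(C)C)CC)C2C(O[Si](C)(C)C)=CC1(O[Si](C)(C)C)CC2(C)C
F4 | step 9 | methyl 2,4-bis(trimethylsilyloxy)-6-[(2R,11S)-11-(tert-butyldimethylsilyloxy)-2-(triethylsilyloxy)tridecyl]benzoate | COC(=O)c1c(O[Si](C)(C)C)cc(O[Si](C)(C)C)cc1C[C@H](O[Si](CC)(CC)CC)CCCCCCCC[C@@H](O[Si](C)(C)C(C)(C)C)CC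
F5 | step 5 | (4R,13S)-13-(tert-butyldimethylsilyloxy)pentadec-1-yn-4-ol | C#CC[C@H](O)CCCCCCCC[C@@H](O[Si](C)(C)C(C)(C)C)CC
F6 | step 5 | (4R,13S)-13-(tert-butyldimethylsilyloxy)-4-(triethylsilyloxy)pentadec-1-yne | C#CC[C@H](O[Si](CC)(CC)CC)CCCCCCCC[C@@H](O[Si](C)(C)C(C)(C)C)CC
F7 | step 4 | 6-chlorohexylmagnesium bromide | ClCCCCCC[Mg]Br
F8 | step 4 | (S)-10-chlorodecan-3-ol | CC[C@H](O)CCCCCCCCl
F9 | step 4 | (S)-tert-butyl[(10-chlorodecan-3-yl)oxy]dimethylsilane | CC[C@H](O[Si](C)(C)C(C)(C)C)CCCCCCCCl
F10 | step 4 | (S)-8-(tert-butyldimethylsilyloxy)decylmagnesium chloride | CC[C@H](O[Si](C)(C)C(C)(C)C)CCCCCCC[Mg]Cl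
F11 | step 4 | (2R,11S)-11-(tert-butyldimethylsilyloxy)-1-chlorotridecan-2-ol | CC[C@H](O[Si](C)(C)C(C)(C)C)CCCCCCCC[C@@H](O)CCl
A1 | alternative 1 | (2R,11R)-1,12-dichlorododecane-2,11-diol | ClC[C@H](O)CCCCCCCC[C@@H](O)CCl
A2 | alternative 1 | (R)-epichlorohydrin | ClC[C@H]1CO1
A3 | alternative 1 | 1,6-bis(bromomagnesio)hexane | Br[Mg]CCCCCC[Mg]Br
A4 | alternative 1 | (2R,2'R)-2,2'-(octane-1,8-diyl)bis(oxirane) | C1O[C@@H]1CCCCCCCC[C@@H]1CO1
A5 | alternative 2 | (R)-3-[(S)-9-hydroxyundecyl]-6,8-bis(methoxymethoxy)isochroman-1-one | CC[C@H](O)CCCCCCCC[C@@H]1Cc2cc(OCOC)cc(OCOC)c2C(=O)O1
A6 | alternative 2 | 2-[(S)-9-hydroxyundecyl]-5,7-bis(methoxymethoxy)indan-1-one (racemic at C2) | CC[C@H](O)CCCCCCCCC1Cc2cc(OCOC)cc(OCOC)c2C1=O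
A7 | alternative 3 | 7-hydroxy-2,2-dimethyl-5-[(2R,11S)-2,11-bis(tert-butyldimethylsilyloxy)tridecyl]-4H-benzo[d][1,3]dioxin-4-one | CC1(C)OC(=O)c2c(O1)cc(O)cc2C[C@H](O[Si](C)(C)C(C)(C)C)CCCCCCCC[C@@H](O[Si](C)(C)C(C)(C)C)CC
A8 | alternative 3 | 6-[(6R,15S)-6,15-bis(tert-butyldimethylsilyloxy)-2,4-dioxoheptadecyl]-2,2-dimethyl-4H-1,3-dioxin-4-one | CC1(C)OC(=O)C=C(CC(=O)CC(=O)C[C@H](O[Si](C)(C)C(C)(C)C)CCCCCCCC[C@@H](O[Si](C)(C)C(C)(C)C)CC)O1
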